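**Plan**

- Chain numbering: heptanoate C1 (ester C=O) to C7 (CH2 on chromone C2). The retrosynthesis cuts C4–C5 first, then the pyranone bonds O1–C2 and C2–C3 (chromone from a 2-hydroxyaryl 1,3-diketone).
- Enabling feature: the C6 carbinol sits between two methylenes, C5 and C7. C7 ends in chromone C2, which is at the carboxylic acid oxidation level, so one extra CO2H on C5 reveals a prochiral 3-oxyglutaric acid. The left half, MeO2C(CH2)3, is glutaric acid monomethyl ester minus CO2. Both halves are glutarates, joined with loss of two CO2.
- Forward order: the benzene ring is bought. The pyranone ring is closed in step 1 (Claisen acylation, then cyclodehydration). The chain is joined in step 4 by decarboxylative C(sp3)–C(sp3) coupling of two redox-active esters. Silyl removal ends the route.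
- Stereochemistry: the only stereocentre (C6, R) comes from the enantiopure (R)-3-silyloxyglutarate half-ester 2. It is never a reacting centre, because the radical is made at the neighbouring C5. The descriptor changes R→S→R along the route only through CIP priorities.
- Protecting groups: phenols stay free, the carboxyl is masked in situ as its lithium salt, and the only protecting group is the TBS ether already present in 2.

Key step: step 4

Assumption: 2 is bought as the single (R)-enantiomer (a bulk building block for statin side chains); if not available it is made by enantioselective methanolysis of commercial 3-(tert-butyldimethylsilyloxy)glutaric anhydride.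

**Route**

Step 1
Reactants: 1 2',6'-dihydroxy-4'-methoxyacetophenone; 2 (R)-3-(tert-butyldimethylsilyloxy)glutaric acid monomethyl ester
Product: 4 (S)-3-(tert-butyldimethylsilyloxy)-4-(5-hydroxy-7-methoxy-4-oxo-4H-chromen-2-yl)butanoic acid, via diketo acid 3 (not isolated)
Conditions: 1 (2.2 equiv), LiHMDS (6.6 equiv), THF, −78 → −10 °C; add 2 pre-treated with LiHMDS (1.0 equiv), −78 → −10 °C; cold 1 M HCl; crude 3, TsOH·H2O (10 mol %), toluene, 60 °C
Reagents that add atoms: none
Why: Crossed Claisen condensation of the O,O,C-trilithio anion of 1 at the methyl ester of 2 (the carboxyl being masked as its lithium salt), then acid-catalysed cyclodehydration of the 2-hydroxyaryl 1,3-diketone should close the pyranone ring; the two phenols of 1 are equivalent, so only the 5-hydroxy-7-methoxy pattern can form, and the stereocentre is not touched.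

Step 2
Reactants: 4 (S)-3-(tert-butyldimethylsilyloxy)-4-(5-hydroxy-7-methoxy-4-oxo-4H-chromen-2-yl)butanoic acid
Product: 5 1,3-dioxoisoindolin-2-yl (S)-3-(tert-butyldimethylsilyloxy)-4-(5-hydroxy-7-methoxy-4-oxo-4H-chromen-2-yl)butanoate
Conditions: N-hydroxyphthalimide (1.1 equiv), DIC (1.1 equiv), DMAP (5 mol %), CH2Cl2, 0 °C → rt
Reagents that add atoms: N-hydroxyphthalimide, ON1C(=O)c2ccccc2C1=O
Why: Carbodiimide (Steglich-type) esterification with the strongly nucleophilic N-hydroxy imide should give the redox-active ester, while the 5-OH, hydrogen-bonded to the C4 carbonyl, is not expected to be acylated.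

Step 3
Reactants: 6 monomethyl glutarate (5-methoxy-5-oxopentanoic acid)
Product: 7 1,3-dioxoisoindolin-2-yl methyl pentanedioate
Conditions: N-hydroxyphthalimide (1.05 equiv), DIC (1.05 equiv), DMAP (5 mol %), CH2Cl2, rt
Reagents that add atoms: N-hydroxyphthalimide, ON1C(=O)c2ccccc2C1=O
Why: The same carbodiimide esterification turns the cheap half-ester into its redox-active ester, with the methyl ester of the target already in place.

Step 4
Reactants: 5 1,3-dioxoisoindolin-2-yl (S)-3-(tert-butyldimethylsilyloxy)-4-(5-hydroxy-7-methoxy-4-oxo-4H-chromen-2-yl)butanoate; 7 1,3-dioxoisoindolin-2-yl methyl pentanedioate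
Product: 8 methyl (R)-6-(tert-butyldimethylsilyloxy)-7-(5-hydroxy-7-methoxy-4-oxo-4H-chromen-2-yl)heptanoate
Conditions: 7 (3 equiv), NiCl2·6H2O (20 mol %), 2,2':6',2''-terpyridine (20 mol %), AgNO3 (0.3 equiv), NMP, Mg anode/RVC cathode, constant current, rt
Reagents that add atoms: none
Why: Each N-acyloxyphthalimide takes up one electron from low-valent Ni(terpyridine) at the silver-coated cathode and fragments with loss of phthalimide anion and CO2, giving the primary radicals at C5 (from 5) and C4 (from 7); nickel captures one radical, combines it with the second, and reductive elimination from the dialkylnickel species forms the C4–C5 bond while the Mg anode supplies the electrons. The closest known reaction type is the Ni-electrocatalytic doubly decarboxylative C(sp3)–C(sp3) cross-coupling of two redox-active esters, which is established for primary/primary pairs. No ring is closed and no stereocentre is created; C6 lies β to the radical carbon, never becomes trigonal, and should be carried over unchanged. The step needs cross-coupling over homo-coupling and reduction of the active esters in preference to the 4-pyranone: the first is secured by the threefold excess of the cheap ester 7 (its dimer is non-polar and separable), the second by the much easier reduction of N-acyloxyphthalimides compared with the electron-rich, hydrogen-bonded 5-hydroxychromone. Attack of the C5 radical on the pyranone C2=C3 bond would need a 4-exo or 5-endo closure and is not expected.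

Step 5
Reactants: 8 methyl (R)-6-(tert-butyldimethylsilyloxy)-7-(5-hydroxy-7-methoxy-4-oxo-4H-chromen-2-yl)heptanoate
Product: 9 Penithochromone O [methyl (R)-6-hydroxy-7-(5-hydroxy-7-methoxy-4-oxo-4H-chromen-2-yl)heptanoate]
Conditions: HF·pyridine, THF/pyridine, 0 °C → rt
Reagents that add atoms: none
Why: Fluoride-mediated desilylation under mildly acidic, non-basic conditions should free the C6 hydroxyl without E1cB loss of the C6 oxygen through the acidic C7 methylene and without touching the methyl ester, with retention at C6 because only the O–Si bond breaks.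

**Compound list**

1 | 2',6'-dihydroxy-4'-methoxyacetophenone | CC(=O)c1c(O)cc(OC)cc1O | starting material
2 | (R)-3-(tert-butyldimethylsilyloxy)glutaric acid monomethyl ester | COC(=O)C[C@H](O[Si](C)(C)C(C)(C)C)CC(=O)O | starting material
3 | (S)-3-(tert-butyldimethylsilyloxy)-7-(2,6-dihydroxy-4-methoxyphenyl)-5,7-dioxoheptanoic acid | OC(=O)C[C@@H](O[Si](C)(C)C(C)(C)C)CC(=O)CC(=O)c1c(O)cc(OC)cc1O | intermediate (not isolated)
4 | (S)-3-(tert-butyldimethylsilyloxy)-4-(5-hydroxy-7-methoxy-4-oxo-4H-chromen-2-yl)butanoic acid | OC(=O)C[C@@H](O[Si](C)(C)C(C)(C)C)Cc1cc(=O)c2c(O)cc(OC)cc2o1 | intermediate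
5 | 1,3-dioxoisoindolin-2-yl (S)-3-(tert-butyldimethylsilyloxy)-4-(5-hydroxy-7-methoxy-4-oxo-4H-chromen-2-yl)butanoate | O=C(C[C@@H](O[Si](C)(C)C(C)(C)C)Cc1cc(=O)c2c(O)cc(OC)cc2o1)ON1C(=O)c2ccccc2C1=O | intermediate
6 | monomethyl glutarate (5-methoxy-5-oxopentanoic acid) | COC(=O)CCCC(=O)O | starting material
7 | 1,3-dioxoisoindolin-2-yl methyl pentanedioate | COC(=O)CCCC(=O)ON1C(=O)c2ccccc2C1=O | intermediate
8 | methyl (R)-6-(tert-butyldimethylsilyloxy)-7-(5-hydroxy-7-methoxy-4-oxo-4H-chromen-2-yl)heptanoate | COC(=O)CCCC[C@@H](O[Si](C)(C)C(C)(C)C)Cc1cc(=O)c2c(O)cc(OC)cc2o1 | intermediate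
9 | Penithochromone O, methyl (R)-6-hydroxy-7-(5-hydroxy-7-methoxy-4-oxo-4H-chromen-2-yl)heptanoate | COC(=O)CCCC[C@@H](O)Cc1cc(=O)c2c(O)cc(OC)cc2o1 | target

**Step count and risks**

Total step count: 5. Longest linear sequence: 4 (steps 1, 2, 4, 5).

Steps most likely to fail:

1. Step 1. The polyanion may act as a base toward the β-silyloxy methyl ester (enolisation, then β-elimination of silanolate) instead of acylating, and the neighbouring lithium carboxylate may slow the acylation. The fallback sets out from 2 and uses an activated acyl donor that should react at −78 °C before any enolisation. The free acid is esterified with tert-butyl 2,2,2-trichloroacetimidate to 1-tert-butyl 5-methyl (S)-3-(tert-butyldimethylsilyloxy)pentanedioate F1. The methyl ester alone is cleaved with LiOH (THF/H2O, 0 °C) to (S)-5-tert-butoxy-3-(tert-butyldimethylsilyloxy)-5-oxopentanoic acid F2. Carbonyldiimidazole converts this into tert-butyl (S)-3-(tert-butyldimethylsilyloxy)-5-(1H-imidazol-1-yl)-5-oxopentanoate F3, which acylates the trilithio anion of 1 at −78 °C to give tert-butyl (S)-3-(tert-butyldimethylsilyloxy)-7-(2,6-dihydroxy-4-methoxyphenyl)-5,7-dioxoheptanoate F4. TFA/CH2Cl2 (0 °C → rt) should then close the pyranone and cleave the tert-butyl ester, with re-silylation by TBSOTf/2,6-lutidine if the silyl ether is partly lost. The fallback comes back to the route at 4.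

2. Step 4. The acidic chelated phenol may protonate alkylnickel intermediates, the pyranone may be reduced at the cathode, and statistical homo-coupling may erode the cross-coupling. The fallback sets out from 5 and replaces the second radical precursor by a preformed nucleophile. Bis(4-methoxy-4-oxobutyl)zinc F5 is prepared from methyl 4-iodobutanoate by iodine–zinc exchange with Et2Zn. It is coupled with 5 under NiCl2·glyme/4,4'-di-tert-butyl-2,2'-bipyridine in THF/DMF at rt (decarboxylative Negishi alkyl–alkyl coupling, no electrolysis), with one extra equivalent of the zinc reagent to cap the phenol as its zinc salt. The fallback comes back to the route at 8.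

3. Step 2. Once the carboxyl is activated, acyl transfer to the phenol of a second molecule (oligomerisation) or base-induced β-elimination of the silyloxy group may compete. The fallback sets out from 2 and joins the chain before any chromone or phenol exists. The acid 2 is converted with N-hydroxyphthalimide/DIC into methyl (S)-3-(tert-butyldimethylsilyloxy)-5-[(1,3-dioxoisoindolin-2-yl)oxy]-5-oxopentanoate F6. Commercial mono-tert-butyl glutarate gives tert-butyl 1,3-dioxoisoindolin-2-yl pentanedioate F7 in the same way. The two are coupled under the electrolysis conditions of step 4 to 8-tert-butyl 1-methyl (R)-3-(tert-butyldimethylsilyloxy)octanedioate F8. Claisen acylation of the trilithio anion of 1 at the methyl ester (the tert-butyl ester is inert) gives tert-butyl (R)-6-(tert-butyldimethylsilyloxy)-10-(2,6-dihydroxy-4-methoxyphenyl)-8,10-dioxodecanoate F9. Methanolic HCl (AcCl in MeOH, rt → 40 °C) should then close the pyranone, cleave the silyl ether and exchange the tert-butyl for the methyl ester. The fallback comes back to the route at 9.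

**Further compounds**

F1 | step 1 | 1-tert-butyl 5-methyl (S)-3-(tert-butyldimethylsilyloxy)pentanedioate | COC(=O)C[C@H](O[Si](C)(C)C(C)(C)C)CC(=O)OC(C)(C)C
F2 | step 1 | (S)-5-tert-butoxy-3-(tert-butyldimethylsilyloxy)-5-oxopentanoic acid | OC(=O)C[C@H](O[Si](C)(C)C(C)(C)C)CC(=O)OC(C)(C)C
F3 | step 1 | tert-butyl (S)-3-(tert-butyldimethylsilyloxy)-5-(1H-imidazol-1-yl)-5-oxopentanoate | O=C(C[C@H](O[Si](C)(C)C(C)(C)C)CC(=O)OC(C)(C)C)n1ccnc1
F4 | step 1 | tert-butyl (S)-3-(tert-butyldimethylsilyloxy)-7-(2,6-dihydroxy-4-methoxyphenyl)-5,7-dioxoheptanoate | CC(C)(C)OC(=O)C[C@@H](O[Si](C)(C)C(C)(C)C)CC(=O)CC(=O)c1c(O)cc(OC)cc1O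
F5 | step 4 | bis(4-methoxy-4-oxobutyl)zinc | COC(=O)CCC[Zn]CCCC(=O)OC
F6 | step 2 | methyl (S)-3-(tert-butyldimethylsilyloxy)-5-[(1,3-dioxoisoindolin-2-yl)oxy]-5-oxopentanoate | COC(=O)C[C@H](O[Si](C)(C)C(C)(C)C)CC(=O)ON1C(=O)c2ccccc2C1=O
F7 | step 2 | tert-butyl 1,3-dioxoisoindolin-2-yl pentanedioate | CC(C)(C)OC(=O)CCCC(=O)ON1C(=O)c2ccccc2C1=O
F8 | step 2 | 8-tert-butyl 1-methyl (R)-3-(tert-butyldimethylsilyloxy)octanedioate | COC(=O)C[C@H](O[Si](C)(C)C(C)(C)C)CCCCC(=O)OC(C)(C)C
F9 | step 2 | tert-butyl (R)-6-(tert-butyldimethylsilyloxy)-10-(2,6-dihydroxy-4-methoxyphenyl)-8,10-dioxodecanoate | CC(C)(C)OC(=O)CCCC[C@@H](O[Si](C)(C)C(C)(C)C)CC(=O)CC(=O)c1c(O)cc(OC)cc1O
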